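**Plan**

- Retrosynthesis: the phenol is first masked as its tert-butyl carbonate. The acyl chain (C1 = ester carbonyl, C37 = methyl) is then cut at C14–C15, and last the ester bond between C1 and the tyrosol oxygen is cut.
- Enabling feature: C2 to C37 are an unbranched run of CH2 groups ending in CH3, with no heteroatom, branch or double bond. C14 and C15 can therefore both be primary alkyl radicals born from carboxylic acids, and the benzene ring lies beyond the ester, thirteen CH2 groups from C14.
- Forward: tyrosol is carbonated at the phenol oxygen, and its primary alcohol is acylated once by pentadecanedioic acid (C1–C14 plus the carboxyl carbon that later leaves as CO2). Co-electrolysis with tetracosanoic acid then adds C15–C37 in a single C–C bond formation.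
- Acid then removes the carbonate. No ring is made at any stage: the benzene ring comes intact with tyrosol.
- Stereochemistry: the target has no stereocentre and no stereogenic double bond, so nothing has to be set or preserved.

Key step: step 3

Remark on the chemistry: acyl-chain positions are counted from the ester carbonyl carbon (C1) to the terminal methyl (C37), and the aryl tert-butyl carbonate is taken to be stable in warm methanol for as long as free carboxylic acid keeps the electrolyte acidic.

**Route**

Step 1
Reactants: 1 tyrosol [4-(2-hydroxyethyl)phenol]; 2 di-tert-butyl dicarbonate
Product: 3 tert-butyl 4-(2-hydroxyethyl)phenyl carbonate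
Conditions: Boc2O (1.05 equiv), 1 M aq. NaOH (1.0 equiv), THF, 0 °C to rt
Reagents that add atoms: di-tert-butyl dicarbonate (2), CC(C)(C)OC(=O)OC(=O)OC(C)(C)C
Why: One equivalent of hydroxide ionises only the phenolic OH (pKa near 10 against about 16 for the primary alcohol), so this chemoselective O-tert-butoxycarbonylation (carbonate formation with Boc2O) should occur at the aryl oxygen alone and leave the hydroxyethyl group free.

Step 2
Reactants: 3 tert-butyl 4-(2-hydroxyethyl)phenyl carbonate; 4 pentadecanedioic acid
Product: 5 15-{2-[4-(tert-butoxycarbonyloxy)phenyl]ethoxy}-15-oxopentadecanoic acid
Conditions: 4 (4 equiv), DCC (1.2 equiv), DMAP (0.1 equiv), THF, 0 °C to rt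
Reagents that add atoms: none
Why: Steglich esterification (carbodiimide activation with DMAP acyl transfer) acylates the unhindered primary alcohol under neutral conditions that spare the aryl carbonate, and the fourfold excess of diacid 4 should statistically favour the half ester over the diester, the unused diacid being recoverable.

Step 3
Reactants: 5 15-{2-[4-(tert-butoxycarbonyloxy)phenyl]ethoxy}-15-oxopentadecanoic acid; 6 tetracosanoic acid
Product: 7 2-[4-(tert-butoxycarbonyloxy)phenyl]ethyl heptatriacontanoate
Conditions: Pt anode and Pt cathode, undivided cell, constant current (ca. 0.2 A cm-2), 6 (4 equiv, neutralised with KOH to 5 mol% of total CO2H before 5 is added), MeOH/hexane, 50 °C, stopped while the electrolyte is still acidic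
Reagents that add atoms: none
Why: At the platinum anode each carboxylate is oxidised by one electron and the acyloxy radicals lose CO2 at once, so tricosyl radicals from 6 and ester-terminated tridecyl radicals from 5 (C14 counted with the ester carbon) arise side by side in the carboxylate layer on the electrode and combine, the crossed pairing forging C14–C15 (mixed Kolbe electrolysis, the classical union of a fatty acid with a dicarboxylic acid half ester). No ring closes and no stereocentre is created, so no mode of closure and no stereocontrol element is involved. Two selectivities are needed: radical coupling must outrun further oxidation to the cation, and crossed coupling must outweigh the homodimer of 5. The first is secured by the substrate, since both radicals are primary, unbranched and free of α-heteroatoms, aided by the high current density, the smooth Pt surface and the weakly acidic medium; the second is only statistical and is biased by feeding 6 in fourfold excess, which should turn most radicals from 5 into 7 and leave a non-polar C46 alkane from 6 that hexane keeps off the anode and chromatography removes. The benzene ring is shielded from the anode by its distance from the carboxylate head group (an ester and thirteen CH2 groups) and by the electron-withdrawing carbonate on its oxygen, and the free-acid buffer keeps methoxide away from the carbonate and the arylethyl ester.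

Step 4
Reactants: 7 2-[4-(tert-butoxycarbonyloxy)phenyl]ethyl heptatriacontanoate
Product: 8 2-(4-hydroxyphenyl)ethyl heptatriacontanoate
Conditions: TFA/CH2Cl2 (1:4), rt
Reagents that add atoms: none
Why: Acidolysis of the tert-butyl carbonate (loss of the tert-butyl cation as 2-methylpropene followed by decarboxylation) should free the phenol, while the saturated primary alkyl ester, which has no acid-labile alkyl group, is inert to anhydrous TFA at room temperature.

**Compound list**

1 | tyrosol, 4-(2-hydroxyethyl)phenol | OCCc1ccc(O)cc1 | starting material
2 | di-tert-butyl dicarbonate | CC(C)(C)OC(=O)OC(=O)OC(C)(C)C | starting material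
3 | tert-butyl 4-(2-hydroxyethyl)phenyl carbonate | OCCc1ccc(OC(=O)OC(C)(C)C)cc1 | intermediate
4 | pentadecanedioic acid | OC(=O)CCCCCCCCCCCCCC(=O)O | starting material
5 | 15-{2-[4-(tert-butoxycarbonyloxy)phenyl]ethoxy}-15-oxopentadecanoic acid | OC(=O)CCCCCCCCCCCCCC(=O)OCCc1ccc(OC(=O)OC(C)(C)C)cc1 | intermediate
6 | tetracosanoic acid | CCCCCCCCCCCCCCCCCCCCCCCC(=O)O | starting material
7 | 2-[4-(tert-butoxycarbonyloxy)phenyl]ethyl heptatriacontanoate | CCCCCCCCCCCCCCCCCCCCCCCCCCCCCCCCCCCCC(=O)OCCc1ccc(OC(=O)OC(C)(C)C)cc1 | intermediate
8 | 2-(4-hydroxyphenyl)ethyl heptatriacontanoate | CCCCCCCCCCCCCCCCCCCCCCCCCCCCCCCCCCCCC(=O)OCCc1ccc(O)cc1 | target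

**Step count and risks**

Total step count: 4. Longest linear sequence: 4 steps (1 → 3 → 5 → 7 → 8).

Steps most likely to fail:

Step 3 (electrolysis). The crossed coupling may be eroded by homo-coupling of each radical and by fouling of the anode with waxy hydrocarbon. The arene or its benzylic position may be oxidised at the anode. The aryl carbonate may be solvolysed, or the arylethyl ester exchanged with methanol, wherever the electrolyte turns basic near the cathode. The fallback takes the aromatic half out of the cell; it sets out from 4 and 6 and returns at 7. Diacid 4 is converted by partial Fischer esterification (MeOH, catalytic H2SO4) into 15-methoxy-15-oxopentadecanoic acid F1. F1 is co-electrolysed with excess 6 at Pt in warm MeOH/hexane, a pairing with nothing oxidisable or base-labile, to give methyl heptatriacontanoate F2. Saponification (KOH, EtOH/toluene, reflux, then HCl) gives heptatriacontanoic acid F3, which is esterified with alcohol 3 (DCC, DMAP, CH2Cl2/THF, 40 °C) to arrive at 7.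

Step 2 (half-ester formation). Both carboxyl groups of the diacid may be acylated, the activated acid may rearrange to an N-acylurea, and the half ester may be hard to separate from the large excess of diacid. The fallback differentiates the two ends with a protecting group; it sets out from 4 and returns at 5. Diacid 4 is heated with benzyl alcohol (1 equiv, catalytic TsOH, toluene, water removal) to give 15-(benzyloxy)-15-oxopentadecanoic acid F4, which is purified before any tyrosol-derived material is committed. Steglich coupling of F4 with 3 (DCC, DMAP, CH2Cl2) gives benzyl 2-[4-(tert-butoxycarbonyloxy)phenyl]ethyl pentadecanedioate F5. Hydrogenolysis (H2, Pd/C, EtOAc, rt) removes the benzyl group without touching the aryl carbonate or the alkyl ester and delivers 5.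

Step 4 (unmasking). The tert-butyl cation may alkylate the liberated phenol ring ortho to the hydroxyl, and cleavage may stall if the waxy substrate is poorly dissolved in the acidic medium. The fallback breaks the carbonate at its carbonyl carbon and not at the tert-butyl–oxygen bond, so no carbocation is formed; it sets out from 7 and returns at 8. Treating 7 with piperidine (CHCl3, rt) transfers the tert-butoxycarbonyl group to nitrogen by aminolysis of the activated aryl carbonate and releases the phenol 8, while the unactivated alkyl ester does not undergo aminolysis at room temperature. The path adds no compound to the list (none F0).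

Further compounds
F1 | step 3 | 15-methoxy-15-oxopentadecanoic acid | COC(=O)CCCCCCCCCCCCCC(=O)O
F2 | step 3 | methyl heptatriacontanoate | CCCCCCCCCCCCCCCCCCCCCCCCCCCCCCCCCCCCC(=O)OC
F3 | step 3 | heptatriacontanoic acid | CCCCCCCCCCCCCCCCCCCCCCCCCCCCCCCCCCCCC(=O)O
F4 | step 2 | 15-(benzyloxy)-15-oxopentadecanoic acid | OC(=O)CCCCCCCCCCCCCC(=O)OCc1ccccc1
F5 | step 2 | benzyl 2-[4-(tert-butoxycarbonyloxy)phenyl]ethyl pentadecanedioate | O=C(OCc1ccccc1)CCCCCCCCCCCCCC(=O)OCCc1ccc(OC(=O)OC(C)(C)C)cc1
F0 | step 4 | none | none
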